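**Retrosynthetic overview** (locants: C1 CH(OAc), C2 CH2, C3 C(OH)iPr, C4 fusion CH, C5 CH(OAr), C6=C7(Me), C8 C=O, C9 CH2, C10 C(Me); O3 and O5 are the oxygens on C3 and C5)
1. Feature: the seven-membered ring C4–C10 carries oxygen at C5 and C8 and methyl at C7, i.e. a 2,5-dioxygenated toluene with C10 inserted between C4 and C9; the C3 tertiary hydroxyl lies β to both C1 and C5.
2. Target ⇐ hydroxy triketone 16: C3–OH-directed hydride delivery to C1 and C5, C5 aroylation, C1 acetylation, phenol release.
3. 16 ⇐ tricyclic dihydroazulenone 14 (fluoride, then dilute acid) ⇐ α-methyl diazo ketone 12 by intramolecular Buchner reaction, which forms C4–C10 and C9–C10.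
4. 12 ⇐ aldehyde 8 (propiophenone aldol, oxidation, debenzoylative diazo transfer) ⇐ phenol-directed asymmetric allylation of ketone 4 and an O3/O5 silylene tether ⇐ 2,5-dimethoxytoluene 1.
5. Ring order: temporary six-membered dioxasiline tether first, then the five- and seven-membered carbocycles together in the key step.

Key step: step 8

Assumption: the (R,R)-enantiomer of allylsilane 5 is taken to deliver allyl to the Re face of the silicon-bound ketone (S at C3); if the sense is the opposite, the (S,S)-enantiomer is used and nothing else changes.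

Step 1
Reactants: 1 2,5-dimethoxytoluene; 2 isobutyryl chloride
Product: 4 1-(2-hydroxy-5-methoxy-4-methylphenyl)-2-methylpropan-1-one, via dimethoxy ketone 3 (not isolated)
Conditions: AlCl3 (2.5 equiv), CH2Cl2, 0 °C to reflux; ice/aq. HCl
Reagents that add atoms: none
Why: Friedel–Crafts acylation should occur para to the methyl group (the position at which this arene is formylated and acylated), and the excess AlCl3 should then cleave only the methoxy group ortho to the new carbonyl through its aluminium chelate, exposing the phenol that directs step 2.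

Step 2
Reactants: 4 1-(2-hydroxy-5-methoxy-4-methylphenyl)-2-methylpropan-1-one; 5 (3aR,7aR)-2-allyl-1,3-bis(4-bromobenzyl)-2-chlorooctahydro-1H-1,3,2-benzodiazasilole
Product: 6 2-[(3S)-3-hydroxy-2-methylhex-5-en-3-yl]-4-methoxy-5-methylphenol
Conditions: 5 (1.5 equiv), toluene, 40 °C; then 1 M aq. NaOH/MeOH, 0 °C, neutralise with NH4Cl
Reagents that add atoms: none
Why: Phenol-directed asymmetric allylation with the strained diamine-derived allylchlorosilane (Leighton allylation), a reagent class shown on hindered 2-hydroxyaryl ketones; the phenol binds silicon, the ketone is activated within the chelate and allyl is delivered to one face, so the C3 stereocentre is set by the (R,R)-diamine.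

Step 3
Reactants: 6 2-[(3S)-3-hydroxy-2-methylhex-5-en-3-yl]-4-methoxy-5-methylphenol
Product: 7 (4S)-4-allyl-2,2-di-tert-butyl-6-methoxy-7-methyl-4-isopropyl-4H-1,3,2-benzodioxasiline
Conditions: t-Bu2Si(OTf)2, 2,6-lutidine, DMF, 0 to 40 °C
Reagents that add atoms: di-tert-butylsilyl bis(trifluoromethanesulfonate), CC(C)(C)[Si](OS(=O)(=O)C(F)(F)F)(OS(=O)(=O)C(F)(F)F)C(C)(C)C
Why: Silylene protection of a 1,3-diol-type pair ties phenol O5 to tertiary O3 in a six-membered ring, which masks both hydroxyls in one step, keeps O3 away from the later carbenoid and locks the C3 substituents relative to the arene plane.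

Step 4
Reactants: 7 (4S)-4-allyl-2,2-di-tert-butyl-6-methoxy-7-methyl-4-isopropyl-4H-1,3,2-benzodioxasiline
Product: 8 2-[(4S)-2,2-di-tert-butyl-6-methoxy-7-methyl-4-isopropyl-4H-1,3,2-benzodioxasilin-4-yl]acetaldehyde
Conditions: OsO4 (2 mol %), NaIO4, 2,6-lutidine, dioxane/H2O, rt
Reagents that add atoms: sodium periodate, [Na+].[O-]I(=O)(=O)=O
Why: Lemieux–Johnson oxidation cleaves the terminal alkene to the C1 aldehyde without touching the electron-rich arene, which ozone could attack.

Step 5
Reactants: 8 2-[(4S)-2,2-di-tert-butyl-6-methoxy-7-methyl-4-isopropyl-4H-1,3,2-benzodioxasilin-4-yl]acetaldehyde; 9 propiophenone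
Product: 10 3-hydroxy-2-methyl-1-phenyl-4-[(4S)-2,2-di-tert-butyl-6-methoxy-7-methyl-4-isopropyl-4H-1,3,2-benzodioxasilin-4-yl]butan-1-one (diastereomer mixture at the two new centres)
Conditions: 9, LiN(i-Pr)2, THF, −78 °C; then 8, −78 °C; aq. NH4Cl
Reagents that add atoms: none
Why: Aldol addition of the lithium enolate of propiophenone forms the C1–C10 bond with the C10 methyl already attached, so the site of the later diazo group is fixed by connectivity and not by regioselective enolisation; both new stereocentres are erased in steps 6 and 7.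

Step 6
Reactants: 10 aldol adduct
Product: 11 2-methyl-1-phenyl-4-[(4S)-2,2-di-tert-butyl-6-methoxy-7-methyl-4-isopropyl-4H-1,3,2-benzodioxasilin-4-yl]butane-1,3-dione
Conditions: Dess–Martin periodinane, pyridine, CH2Cl2, 0 °C to rt
Reagents that add atoms: none
Why: Dess–Martin oxidation of the secondary alcohol should give the 2-methyl-1,3-diketone under buffered conditions that the silylene and the aryl ether tolerate.

Step 7
Reactants: 11 2-methyl-1,3-diketone
Product: 12 3-diazo-1-[(4S)-2,2-di-tert-butyl-6-methoxy-7-methyl-4-isopropyl-4H-1,3,2-benzodioxasilin-4-yl]butan-2-one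
Conditions: 4-acetamidobenzenesulfonyl azide, DBU, MeCN, 0 °C to rt
Reagents that add atoms: 4-acetamidobenzenesulfonyl azide, CC(=O)Nc1ccc(cc1)S(=O)(=O)N=[N+]=[N-]
Why: Deacylative (debenzoylative) Regitz diazo transfer: the azide adds at C10 and the triazene nitrogen should attack the benzoyl carbonyl and not the C1 carbonyl, which is shielded by the neopentyl-type C2 methylene, so benzoyl leaves as the N-acylsulfonamide and the α-methyl diazo ketone remains.

Step 8
Reactants: 12 α-methyl diazo ketone
Product: 14 (3S,10S)-8a-methyl-3,8a-dihydroazulen-1(2H)-one with C3 isopropyl, O3–Si(t-Bu)2–O5 bridge (C4=C5 silyl enol ether), C6=C7 methyl and C8=C9 methyl enol ether, via norcaradiene 13 (not isolated)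
Conditions: Rh2(OAc)4 (1 mol %), CH2Cl2, 40 °C, slow addition of 12; filtration through Et3N-deactivated silica
Reagents that add atoms: none
Why: Rh2(OAc)4 should expel N2 from 12 to give the electrophilic C10 carbenoid, which cyclopropanates the ipso/ortho C4–C9 bond to norcaradiene 13, and 6π electrocyclic opening of 13 breaks C4–C9 to give cycloheptatriene 14. The closest known reaction is the intramolecular Buchner reaction of 1-diazo-4-arylbutan-2-ones and their α-methyl homologues (2-diazo-5-arylpentan-3-ones) to 3,8a-dihydroazulen-1(2H)-ones. The five-membered ring closes by C4–C10 bond formation in the tethered cyclopropanation, and the seven-membered ring arises by expansion of the benzene ring when C9–C10 forms and C4–C9 breaks. The new stereocentre C10 is controlled by C3 through the silylene: O3 is held in the arene plane next to O5, so C2 and isopropyl lie on opposite faces, the carbenoid can reach only the face carrying C2, and the cis fusion of the five-membered ring onto the cyclopropane then places the C10 methyl cis to O3 and trans to isopropyl. The step needs addition at C4–C9 and not C4–C5 (C5 bears the silyloxy group and the tether geometry points C2 toward C9) and must outrun 1,2-hydride shift, insertion into the isopropyl C–H (β to oxygen, deactivated), ylide formation at the hindered O3 and rearomatisation of 13 to a 2-tetralone (neutral conditions, immediate use).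

Step 9
Reactants: 14 silylene-bridged dihydroazulenone
Product: 16 (3S,3aS,8aS)-3-hydroxy-6,8a-dimethyl-3-isopropyl-3,3a,8,8a-tetrahydroazulene-1,4,7(2H)-trione (C1, C5, C8 ketones; trans ring fusion), via C8 enol ether hydroxy diketone 15 (not isolated)
Conditions: HF·pyridine, pyridine, THF, 0 °C to rt; then 1 M aq. HCl, THF, 0 °C
Reagents that add atoms: water, O
Why: Fluoride should cleave the silylene at the enol oxygen first, and the C5 enol is then protonated at C4 while O3 still carries the bulky fluorosilyl group, on the face opposite that group and the axial C10 methyl, which gives the trans ring fusion (also the more stable one, with C5 anti to isopropyl); the non-acidic first stage avoids ionisation of the C3 oxygen, which is allylic to the C4=C5 enol ether, and only afterwards is the C8 methyl enol ether hydrolysed by dilute acid.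

Step 10
Reactants: 16 hydroxy triketone
Product: 17 (1R,3S,3aR,4R,8aS)-1,3,4-trihydroxy-6,8a-dimethyl-3-isopropyl-2,3,3a,4,8,8a-hexahydroazulen-7(1H)-one (C1, C3, C5 triol; C8 enone)
Conditions: Me4NBH(OAc)3 (excess), MeCN/AcOH (1:1), −30 °C to rt
Reagents that add atoms: none
Why: Saksena–Evans hydroxyl-directed reduction: the C3 hydroxyl exchanges onto boron and delivers hydride through six-membered transition states to the two β-carbonyls C1 and C5 on the face that bears O3, which sets C1 (hydroxyl trans to C3–OH and to the C10 methyl) and C5 (hydroxyl anti to C3–OH), while the C8 ketone has no β-hydroxyl and is not reduced by this mild hydride.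

Step 11
Reactants: 18 4-hydroxybenzoic acid
Product: 20 4-(tert-butyldimethylsilyloxy)benzoic acid, via bis-silyl derivative 19 (not isolated)
Conditions: TBSCl (2.5 equiv), imidazole, DMF, rt; then AcOH/THF/H2O, rt
Reagents that add atoms: tert-butyldimethylsilyl chloride, CC(C)(C)[Si](C)(C)Cl
Why: Silylation of both acidic hydroxyls followed by selective hydrolysis of the labile silyl ester is standard protecting-group chemistry and leaves the aryl silyl ether.

Step 12
Reactants: 17 triol; 20 4-(tert-butyldimethylsilyloxy)benzoic acid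
Product: 21 C5 4-(tert-butyldimethylsilyloxy)benzoate of 17 (C1 and C3 hydroxyls free)
Conditions: 20 (1.05 equiv), DCC, DMAP, CH2Cl2, −10 °C to rt
Reagents that add atoms: none
Why: Steglich esterification should select the allylic C5 hydroxyl, whose neighbour C4 carries only hydrogen on the same face, over the C1 hydroxyl, which is neopentylic (next to quaternary C10) and 1,3-cis to the isopropyl group, and over the tertiary C3 hydroxyl.

Step 13
Reactants: 21 C5 ester
Product: 22 C1 acetate, C5 4-(tert-butyldimethylsilyloxy)benzoate (silyl-protected target)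
Conditions: Ac2O, Et3N, DMAP, CH2Cl2, rt
Reagents that add atoms: acetic anhydride, CC(=O)OC(C)=O
Why: DMAP-catalysed acetylation of the only remaining secondary hydroxyl (C1); the hindered tertiary C3 hydroxyl should not react at room temperature.

Step 14
Reactants: 22 silyl-protected target
Product: 23 target, (1R,3S,3aR,4R,8aS)-1-acetoxy-3-hydroxy-6,8a-dimethyl-7-oxo-3-isopropyl-1,2,3,3a,4,7,8,8a-octahydroazulen-4-yl 4-hydroxybenzoate
Conditions: HF·pyridine, pyridine, THF, 0 °C
Reagents that add atoms: none
Why: Buffered fluoride cleavage of the aryl silyl ether should leave both esters, the enone and the tertiary alcohol untouched.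

**Compound list**
1 | 2,5-dimethoxytoluene | COc1ccc(OC)c(C)c1 | starting material
2 | isobutyryl chloride | CC(C)C(Cl)=O | starting material
3 | 1-(2,5-dimethoxy-4-methylphenyl)-2-methylpropan-1-one | COc1cc(C(=O)C(C)C)c(OC)cc1C | intermediate
4 | 1-(2-hydroxy-5-methoxy-4-methylphenyl)-2-methylpropan-1-one | COc1cc(C(=O)C(C)C)c(O)cc1C | intermediate
5 | (3aR,7aR)-2-allyl-1,3-bis(4-bromobenzyl)-2-chlorooctahydro-1H-1,3,2-benzodiazasilole | C=CC[Si]1(Cl)N(Cc2ccc(Br)cc2)[C@@H]2CCCC[C@H]2N1Cc1ccc(Br)cc1 | starting material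
6 | 2-[(3S)-3-hydroxy-2-methylhex-5-en-3-yl]-4-methoxy-5-methylphenol | C=CC[C@](O)(C(C)C)c1cc(OC)c(C)cc1O | intermediate
7 | (4S)-4-allyl-2,2-di-tert-butyl-6-methoxy-7-methyl-4-isopropyl-4H-1,3,2-benzodioxasiline | C=CC[C@@]1(C(C)C)O[Si](C(C)(C)C)(C(C)(C)C)Oc2cc(C)c(OC)cc12 | intermediate
8 | 2-[(4S)-2,2-di-tert-butyl-6-methoxy-7-methyl-4-isopropyl-4H-1,3,2-benzodioxasilin-4-yl]acetaldehyde | O=CC[C@@]1(C(C)C)O[Si](C(C)(C)C)(C(C)(C)C)Oc2cc(C)c(OC)cc12 | intermediate
9 | propiophenone | CCC(=O)c1ccccc1 | starting material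
10 | 3-hydroxy-2-methyl-1-phenyl-4-[(4S)-benzodioxasilin-4-yl]butan-1-one (silylene as in 8; diastereomer mixture) | CC(C(=O)c1ccccc1)C(O)C[C@@]1(C(C)C)O[Si](C(C)(C)C)(C(C)(C)C)Oc2cc(C)c(OC)cc12 | intermediate
11 | 2-methyl-1-phenyl-4-[(4S)-benzodioxasilin-4-yl]butane-1,3-dione (silylene as in 8) | CC(C(=O)c1ccccc1)C(=O)C[C@@]1(C(C)C)O[Si](C(C)(C)C)(C(C)(C)C)Oc2cc(C)c(OC)cc12 | intermediate
12 | 3-diazo-1-[(4S)-2,2-di-tert-butyl-6-methoxy-7-methyl-4-isopropyl-4H-1,3,2-benzodioxasilin-4-yl]butan-2-one | CC(=[N+]=[N-])C(=O)C[C@@]1(C(C)C)O[Si](C(C)(C)C)(C(C)(C)C)Oc2cc(C)c(OC)cc12 | intermediate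
13 | norcaradiene valence isomer of 14 (cyclopropane C4–C9–C10) | O=C1C[C@@]2(C(C)C)O[Si](C(C)(C)C)(C(C)(C)C)OC3=CC(C)=C(OC)[C@H]4[C@@]1(C)[C@@]234 | intermediate
14 | (3S,10S)-silylene-bridged 8a-methyl-3,8a-dihydroazulen-1(2H)-one (C4=C5–O–Si, C6=C7 methyl, C8(OMe)=C9) | O=C1C[C@@]2(C(C)C)O[Si](C(C)(C)C)(C(C)(C)C)OC3=C2[C@]1(C)C=C(OC)C(C)=C3 | intermediate
15 | trans-fused C3-hydroxy C1,C5-diketone with C8 methyl enol ether | O=C1C[C@](O)(C(C)C)[C@H]2C(=O)C=C(C)C(OC)=C[C@]12C | intermediate
16 | (3S,3aS,8aS)-3-hydroxy-6,8a-dimethyl-3-isopropyl-3,3a,8,8a-tetrahydroazulene-1,4,7(2H)-trione | O=C1C[C@](O)(C(C)C)[C@H]2C(=O)C=C(C)C(=O)C[C@]12C | intermediate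
17 | (1R,3S,3aR,4R,8aS)-1,3,4-trihydroxy-6,8a-dimethyl-3-isopropyl-2,3,3a,4,8,8a-hexahydroazulen-7(1H)-one | O[C@@H]1C[C@](O)(C(C)C)[C@H]2[C@H](O)C=C(C)C(=O)C[C@]12C | intermediate
18 | 4-hydroxybenzoic acid | OC(=O)c1ccc(O)cc1 | starting material
19 | tert-butyldimethylsilyl 4-(tert-butyldimethylsilyloxy)benzoate | CC(C)(C)[Si](C)(C)OC(=O)c1ccc(O[Si](C)(C)C(C)(C)C)cc1 | intermediate
20 | 4-(tert-butyldimethylsilyloxy)benzoic acid | OC(=O)c1ccc(O[Si](C)(C)C(C)(C)C)cc1 | intermediate
21 | C5 4-(tert-butyldimethylsilyloxy)benzoate of triol 17 | O[C@@H]1C[C@](O)(C(C)C)[C@H]2[C@H](OC(=O)c3ccc(O[Si](C)(C)C(C)(C)C)cc3)C=C(C)C(=O)C[C@]12C | intermediate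
22 | C1 acetate of 21 (silyl-protected target) | CC(=O)O[C@@H]1C[C@](O)(C(C)C)[C@H]2[C@H](OC(=O)c3ccc(O[Si](C)(C)C(C)(C)C)cc3)C=C(C)C(=O)C[C@]12C | intermediate
23 | target, (1R,3S,3aR,4R,8aS)-1-acetoxy-3-hydroxy-6,8a-dimethyl-7-oxo-3-isopropyl-1,2,3,3a,4,7,8,8a-octahydroazulen-4-yl 4-hydroxybenzoate | CC(=O)O[C@@H]1C[C@](O)(C(C)C)[C@H]2[C@H](OC(=O)c3ccc(O)cc3)C=C(C)C(=O)C[C@]12C | target

**Totals:** 14 steps; longest linear sequence 13 steps (steps 1–10 and 12–14).

**Steps most likely to fail**

Step 8. The α-methyl carbenoid may undergo 1,2-hydride migration to the vinyl ketone faster than it adds to the arene, and the donor–acceptor cyclopropane of the norcaradiene may open and rearomatise to a 2-tetralone. Fallback: the methyl group is brought in after the ring expansion. Setting out from aldehyde 8, MeMgBr addition would give the secondary alcohol F1 and Dess–Martin oxidation the methyl ketone F2. Kinetic enolisation at the methyl group (LiN(SiMe3)2, −78 °C) and trifluoroacetylation with CF3CO2CH2CF3 would give the trifluoroacetyl diketone F3 in the flask, and detrifluoroacetylative diazo transfer (MsN3, Et3N, aq. MeCN) the terminal diazo ketone F4, whose carbenoid has no β-hydrogen. Its Buchner reaction with Rh2(OAc)4, the parent and best-documented case, would give the 8a-H dihydroazulenone F5. C-methylation of the C10 enolate of F5 (KOt-Bu, MeI, THF, −78 °C) on the face away from the C3 isopropyl group comes back to the route at 14.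

Step 9. Protonation of the C5 enol from the face syn to the C10 methyl would give the cis ring fusion, and acid or base could remove the C3 oxygen. Fallback: thermodynamic instead of kinetic control of C4. Setting out from 14, the same unmasking would be carried through to the cis-fused hydroxy triketone F6. F6 would be equilibrated at C4 through the C5 enol with a weak amine base (imidazole, CHCl3/MeOH, 40 °C), too weak to form the C3 alkoxide that retro-aldol cleavage needs. The trans isomer, with the C4–C5 bond anti to isopropyl and a hydrogen bond from the C3 hydroxyl to the C5 carbonyl, is 16, where the route is rejoined.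

Step 12. Site selectivity between the C5 and C1 hydroxyls may be poor, giving the wrong mono-ester or the bis-ester. Fallback: differentiation by oxidation state instead of by acylation rate. Setting out from triol 17, MnO2 would oxidise only the allylic C5 hydroxyl to the C1-hydroxy enedione F7. Acetylation (Ac2O, DMAP) of its only secondary hydroxyl would give the C1 acetate F8. A second C3-hydroxyl-directed reduction with Me4NBH(OAc)3 would give the C5 alcohol F9, whose only secondary hydroxyl is esterified with 20 (DCC, DMAP) to come back to the route at 22.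

**Further compounds**
F1 | step 8 | 1-[(4S)-2,2-di-tert-butyl-6-methoxy-7-methyl-4-isopropyl-4H-1,3,2-benzodioxasilin-4-yl]propan-2-ol (carbinol epimers) | CC(O)C[C@@]1(C(C)C)O[Si](C(C)(C)C)(C(C)(C)C)Oc2cc(C)c(OC)cc12
F2 | step 8 | 1-[(4S)-2,2-di-tert-butyl-6-methoxy-7-methyl-4-isopropyl-4H-1,3,2-benzodioxasilin-4-yl]propan-2-one | CC(=O)C[C@@]1(C(C)C)O[Si](C(C)(C)C)(C(C)(C)C)Oc2cc(C)c(OC)cc12
F3 | step 8 | 1,1,1-trifluoro-5-[(4S)-2,2-di-tert-butyl-6-methoxy-7-methyl-4-isopropyl-4H-1,3,2-benzodioxasilin-4-yl]pentane-2,4-dione | O=C(CC(=O)C(F)(F)F)C[C@@]1(C(C)C)O[Si](C(C)(C)C)(C(C)(C)C)Oc2cc(C)c(OC)cc12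
F4 | step 8 | 1-diazo-3-[(4S)-2,2-di-tert-butyl-6-methoxy-7-methyl-4-isopropyl-4H-1,3,2-benzodioxasilin-4-yl]propan-2-one | [N-]=[N+]=CC(=O)C[C@@]1(C(C)C)O[Si](C(C)(C)C)(C(C)(C)C)Oc2cc(C)c(OC)cc12
F5 | step 8 | 8a-H analogue of 14 (C10 bears hydrogen instead of methyl) | O=C1C[C@@]2(C(C)C)O[Si](C(C)(C)C)(C(C)(C)C)OC3=C2[C@@H]1C=C(OC)C(C)=C3
F6 | step 9 | cis-fused C4 epimer of hydroxy triketone 16 | O=C1C[C@](O)(C(C)C)[C@@H]2C(=O)C=C(C)C(=O)C[C@]12C
F7 | step 12 | C1,C3-dihydroxy C5,C8-enedione (trans-fused) | O[C@@H]1C[C@](O)(C(C)C)[C@H]2C(=O)C=C(C)C(=O)C[C@]12C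
F8 | step 12 | C1 acetate of F7 | CC(=O)O[C@@H]1C[C@](O)(C(C)C)[C@H]2C(=O)C=C(C)C(=O)C[C@]12C
F9 | step 12 | C1 acetate, C3,C5-diol, C8 enone | CC(=O)O[C@@H]1C[C@](O)(C(C)C)[C@H]2[C@H](O)C=C(C)C(=O)C[C@]12C
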